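## Structural features

The target is a guaiane. Ring A is a cyclopentane (C1–C5) fused through C1 and C5 to ring B, a cycloheptene (C1, C5, C6, C7, C8, C9, C10). Its only C=C bond is the tetrasubstituted ring-fusion alkene C1=C10, with methyl C14 on C10. Five stereocentres are contiguous along C4–C5–C6–C7–C8: a tertiary carbinol at C4 (OH β, methyl α), the ring-fusion hydrogen at C5 (α), a free secondary carbinol at C6 (OH β), the isopropyl-bearing C7 (isopropyl β) and the acylated carbinol at C8 (oxygen α). In CIP terms this is 4S,5S,6R,7S,8S. The 4-OH and 6-OH are syn across C5, the 6-OH is cis to the isopropyl group, and the C8 ester is 1,3-anti to the 6-OH. The fragile groups are the tertiary homoallylic C4 alcohol (acid-induced dehydration), the aryl ester beside a free 1,3-hydroxyl (acyl migration, solvolysis), the free phenol, and the C1=C10 alkene, which can move into conjugation once C8 is a carbonyl. The real difficulty is to set C5 and C6 against the quaternary C4 while closing the seven-membered ring with the alkene fixed at C1=C10, and then to build C7 and C8 next to the C6 oxygen. The key step uses the fact that the C5–C6 bond lies opposite C9 in ring B and that C1=C10 together with a C7=C8 enol ether makes a cyclohepta-1,4-diene. A C8–C9–C10 cyclopropane with alkenyl arms C1=C5 (ring A) and C7=C6 is therefore the retron.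

## Logic of the disconnections

**26 ⇒ 25.** The two O–Si bonds (C4–O and the phenol) are cut. Both fall in one buffered fluoride treatment, so the tertiary alcohol and the phenol stay masked through the acylation. The forward step must not move the ester to O6 or cleave it, hence acetic acid buffering.

**25 ⇒ 20 + 23.** The C8–O acyl bond is cut, which removes the whole aryl unit as an acid made in one step from 21. The forward step must acylate O8 and not O6. It relies on O6 being flanked by two branched carbons and shielded by the syn C4 silyl ether.

**20 ⇒ 19 ⇒ 18.** The C8–H bond and then the O6–benzyl bond are cut. A free 6-hydroxyl can carry hydride to the β face of the C8 carbonyl and so give the 1,3-anti diol. The 4-methoxybenzyl ether is chosen because it leaves under neutral oxidative conditions. The forward steps must keep the β-hydroxy ketone intact and make the internal hydride delivery faster than any external one.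

**18 ⇒ 17.** The C7–H bond is cut and the ketone returns to the C7=C8 silyl enol ether, which is what the pericyclic step delivers. The forward step must protonate C7 kinetically on the α face without eliminating the C6 oxygen.

**17 ⇒ 16.** The C5–C6 bond is cut and C8–C10 is re-formed. This removes ring B and two stereocentres and leaves a cyclopropane whose two alkenyl arms are ring A and an enol ether. The forward step needs the arms cis, the C6 oxygen trans to C8 on its alkene, and one defined cyclopropane configuration relative to C4.

**16 ⇒ 15.** The C8–C9 and C9–C10 bonds are cut (loss of CH2), leaving a tetrasubstituted silyl enol ether. Three points of design follow: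
- A free C4 hydroxyl cannot steer this step. It is allylic to C1=C5 and would deliver the carbenoid there, and it lies anti to C10 across C5=C1, out of reach of C10=C8. It is therefore kept silylated.
- The face of attack is assigned to a chiral ligand on zinc.
- The forward step must also prefer the siloxy alkene over the 4-methoxybenzyl enol ether and add syn.

**15 ⇒ 14.** The O–Si and C14–H bonds are cut, giving an α-methylene ketone. Enolisation of the corresponding saturated ketone would place C1 cis to oxygen and lead to the trans-dialkenylcyclopropane. Conjugate delivery of hydrogen to C14 through the s-cis enone places oxygen cis to C14 instead, which is the required geometry.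

**14 ⇒ 13 ⇒ 12.** The oxidation level at C8 is adjusted. Then C1–C5 and C10=C14 are cut and the C5=C14 vinyl group and C1≡C10 alkyne are restored (enyne metathesis retron). Ring A and the 2-acyl diene collapse to a linear enyne, and both vinyl carbons of 1 are kept. The forward step must close in the exo mode and tolerate the enol ether and the free carbinol.

**12 ⇒ 5 + 10.** The C8–C10 bond is cut between an acetylide and an aldehyde. The molecule divides into a chiral C10 fragment and an achiral C5 fragment with its ether oxygen. The forward addition must be 1,2 and the work-up non-acidic.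

**5 ⇒ 4 ⇒ 2 ⇒ 1.** The C1≡C10 bond is cut (one-carbon homologation), then the trisubstituted alkene is restored (ozonolysis retron) and the O–Si bond is cut. C4 comes unchanged from the chiral pool. The forward ozonolysis must spare the vinyl group.

**10 ⇒ 9 ⇒ 8 ⇒ 7 ⇒ 6.** The oxidation level at C8 is adjusted, the O–CH2Ar bond is cut, and the C6–C7 bond is cut (formylation retron). The forward O-alkylation must give the E enol ether, because that geometry decides C6.

**23 ⇒ 21.** The aryl O–Si bond is cut. The phenol is masked as a fluoride-labile ether that leaves together with the C4 silyl ether.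

## Other disconnections considered

Alternative 1: The cut is at C1–C5 and C5–C6, both made from one carbenoid carbon. The aryl diazoketone A1 would be decomposed by a chiral dirhodium carboxylate. The C5 carbenoid adds to the arene C1–C6 bond and the norcaradiene opens to the azulenone A2 (Buchner reaction), closing rings A and B at once. In its favour, the arene already holds C14, the isopropyl group and the C8 oxygen, and the bicyclic core is reached in very few steps. On step economy to the ring system this is better than the chosen plan. On catalyst control of one absolute configuration the two plans are equal. Against it here: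
- C5 of A2 is doubly allylic and α to the C4 ketone, so it can be lost by enolisation or hydrogen shifts.
- C15 must then be added to C4 under control of that single centre.
- Three ring-B alkenes must be told apart so that only C1=C10 survives.
- A syn hydroboration of C6=C7 would place the 6-hydroxyl trans to the isopropyl group, the opposite of what is needed.
- The carbenoid must also choose the C1–C6 bond over the methyl-bearing C1–C10 bond and over aromatic C–H insertion.

The chosen plan is longer to the bicycle but delivers C5, C6, the C6 oxygen and a C8 carbonyl equivalent with only one alkene left.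

Alternative 2: The cut is at C1–C2 and C10–C14. Halogen–lithium exchange at C2 of the iodoalkyne A3, 5-exo-dig syn-carbolithiation of C1≡C10 and retentive methylation of the C10 vinyllithium would give the alkylidenecyclopentane A4 with C9 cis to C5. In its favour, the tetrasubstituted alkene geometry follows from a stereospecific syn addition, and C4 and C5 are set early by conventional acyclic chemistry. That is better than the chosen plan, which relies on a reagent-controlled cyclopropanation to relate C5 to C4. On the position of the alkene the two plans are equal, since the sigmatropic step also leaves no choice. Against it here, A4 lacks C7 and the isopropyl group. Ring B and the whole C6–C7–C8 triad would still have to be made in a later seven-membered closure between two carbonyl termini and a one-carbon linchpin. That is the hardest part of the molecule and is left unsolved. On step economy and on the mechanism that sets the stereotriad the chosen plan is the stronger.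

Alternative 3: The cut is at C1–C5 across a ten-membered ring. A Lewis acid would open the cis-4,5-epoxide A5 while C1 of the 1(10)-alkene attacks C5 with inversion, and the C10 cation would lose H1 to give A6, the bis-silyl ether of the target. In its favour, the step is biomimetic and stereospecific at C4 (retention) and C5 (inversion). It gives the complete skeleton with every substituent, so only one deprotection remains. On economy after the key step and on how C4 and C5 are related it is better than the chosen plan. Against it here:
- A5 is a ten-membered E,Z-diene monoepoxide that already carries the C6–C8 triad and the ester. Its ring closure and face-selective epoxidation are a larger problem than the one solved.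
- The proton loss is not constrained to H1; H9 and H14 compete.
- The C6 silyloxy group retards ionisation at C5.
- The C8 ester can capture the C10 cation.

The chosen plan uses a concerted step with fixed regiochemistry and an easier precursor, at the cost of a longer endgame.

Key step: step 13

Assumption: guaiane numbering is used for every intermediate (C14 is the methyl on C10, C9 the cyclopropane methylene); (S)-linalool of high enantiomeric purity is taken as purchasable; the C8 carbinol centre in 12 and 13 is carried as both epimers because it is oxidised in step 10.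

## Route

Step 1
Reactants: 1 (S)-linalool
Product: 2 triethyl{[(3S)-3,7-dimethylocta-1,6-dien-3-yl]oxy}silane
Conditions: TESOTf, 2,6-lutidine, CH2Cl2, −78 → 0 °C
Reagents that add atoms: triethylsilyl trifluoromethanesulfonate CC[Si](CC)(CC)OS(=O)(=O)C(F)(F)F
Why: Silylation of a tertiary allylic alcohol with a silyl triflate and a hindered pyridine base; C4 is untouched, and the ether masks the hydroxyl that would otherwise steer a zinc carbenoid onto the neighbouring ring alkene in step 12.

Step 2
Reactants: 2 triethyl{[(3S)-3,7-dimethylocta-1,6-dien-3-yl]oxy}silane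
Product: 4 (4S)-4-methyl-4-(triethylsilyloxy)hex-5-enal, via secondary ozonide 3 (not isolated)
Conditions: O3, CH2Cl2, −78 °C (Sudan Red 7B end point); then PPh3, −78 °C → rt
Reagents that add atoms: ozone [O-][O+]=O
Why: Chemoselective ozonolysis with reductive work-up: ozone attacks the electron-rich trisubstituted alkene far faster than the vinyl group on the siloxy-bearing quaternary carbon, and the indicator stops the reaction before the vinyl group is touched.

Step 3
Reactants: 4 (4S)-4-methyl-4-(triethylsilyloxy)hex-5-enal
Product: 5 triethyl{[(3S)-3-methylhept-1-en-6-yn-3-yl]oxy}silane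
Conditions: dimethyl (1-diazo-2-oxopropyl)phosphonate, K2CO3, MeOH, 0 °C → rt
Reagents that add atoms: dimethyl (1-diazo-2-oxopropyl)phosphonate COP(=O)(OC)C(=[N+]=[N-])C(C)=O
Why: Seyferth–Gilbert homologation with the Ohira–Bestmann reagent converts the aldehyde into the terminal alkyne under mild carbonate conditions that a tertiary silyl ether tolerates; the added carbon becomes C10.

Step 4
Reactants: 6 methyl isovalerate
Product: 7 methyl 2-formyl-3-methylbutanoate
Conditions: HCO2Me, TiCl4, Et3N, CH2Cl2, 0 °C
Reagents that add atoms: methyl formate COC=O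
Why: Titanium-mediated crossed Claisen condensation of an ester with methyl formate; the formyl ester is held as its titanium enolate until work-up and exists largely as the enol; the added carbon becomes C6.

Step 5
Reactants: 7 methyl 2-formyl-3-methylbutanoate
Product: 8 methyl (2E)-3-[(4-methoxybenzyl)oxy]-2-(propan-2-yl)prop-2-enoate
Conditions: 4-MeOC6H4CH2Cl, Cs2CO3, DMF, 0 °C → rt
Reagents that add atoms: 4-methoxybenzyl chloride COc1ccc(CCl)cc1
Why: O-Alkylation of the formyl ester enolate in a dipolar aprotic solvent (C-alkylation would build a quaternary centre beside the isopropyl group); as in β-alkoxyacrylate syntheses the E isomer with the ether oxygen trans to the ester is the expected, thermodynamically preferred product, and this geometry later decides C6.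

Step 6
Reactants: 8 methyl (2E)-3-[(4-methoxybenzyl)oxy]-2-(propan-2-yl)prop-2-enoate
Product: 9 (2E)-3-[(4-methoxybenzyl)oxy]-2-(propan-2-yl)prop-2-en-1-ol
Conditions: i-Bu2AlH, CH2Cl2, −78 °C; aq. potassium sodium tartrate
Reagents that add atoms: none
Why: Reduction of an unsaturated ester to the allylic alcohol with an aluminium hydride at low temperature; the tartrate work-up stays non-acidic because the γ-alkoxy allylic alcohol ionises easily.

Step 7
Reactants: 9 (2E)-3-[(4-methoxybenzyl)oxy]-2-(propan-2-yl)prop-2-en-1-ol
Product: 10 (2E)-3-[(4-methoxybenzyl)oxy]-2-(propan-2-yl)prop-2-enal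
Conditions: MnO2, CH2Cl2, rt
Reagents that add atoms: none
Why: Allylic alcohol oxidation with MnO2 under neutral conditions gives the vinylogous formate; the E isomer (ether oxygen trans to the formyl group) is also the thermodynamically preferred one, so the geometry should hold.

Step 8
Reactants: 5 triethyl{[(3S)-3-methylhept-1-en-6-yn-3-yl]oxy}silane; 10 (2E)-3-[(4-methoxybenzyl)oxy]-2-(propan-2-yl)prop-2-enal
Product: 12 (1E,8S)-1-[(4-methoxybenzyl)oxy]-8-methyl-2-(propan-2-yl)-8-(triethylsilyloxy)deca-1,9-dien-4-yn-3-ol (both C3 epimers), via lithium acetylide 11 (not isolated)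
Conditions: n-BuLi, THF, −78 °C; then 10, −78 → −30 °C; aq. NaHCO3
Reagents that add atoms: none
Why: 1,2-Addition of a lithium acetylide (a hard nucleophile) to the carbonyl carbon of a β-alkoxy enal forms the C8–C10 bond; the new carbinol centre is formed unselectively and is erased in step 10, and a basic quench avoids the acid-induced allylic transposition of the product.

Step 9
Reactants: 12 (1E,8S)-1-[(4-methoxybenzyl)oxy]-8-methyl-2-(propan-2-yl)-8-(triethylsilyloxy)deca-1,9-dien-4-yn-3-ol
Product: 13 (4E)-5-[(4-methoxybenzyl)oxy]-2-[(3S)-3-methyl-3-(triethylsilyloxy)cyclopent-1-en-1-yl]-4-(propan-2-yl)penta-1,4-dien-3-ol (both C3 epimers)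
Conditions: second-generation Grubbs catalyst RuCl2(=CHPh)(H2IMes)(PCy3) (5 mol %), ethylene (1 atm), CH2Cl2, 40 °C
Reagents that add atoms: none
Why: Ring-closing enyne metathesis in the exo mode: the alkylidene formed at the vinyl group adds to the alkyne, C1–C5 closes the five-membered ring, and the vinyl CH2 is passed to C10 as the exocyclic methylene that becomes C14; the hindered trisubstituted enol ether should not compete and C4 is untouched.

Step 10
Reactants: 13 (4E)-5-[(4-methoxybenzyl)oxy]-2-[(3S)-3-methyl-3-(triethylsilyloxy)cyclopent-1-en-1-yl]-4-(propan-2-yl)penta-1,4-dien-3-ol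
Product: 14 (4E)-5-[(4-methoxybenzyl)oxy]-2-[(3S)-3-methyl-3-(triethylsilyloxy)cyclopent-1-en-1-yl]-4-(propan-2-yl)penta-1,4-dien-3-one
Conditions: MnO2, CH2Cl2, rt
Reagents that add atoms: none
Why: MnO2 oxidation of a doubly allylic alcohol gives the cross-conjugated dienone without acid, so neither Nazarov cyclisation nor enol ether hydrolysis is triggered; the 2-acyl diene is used at once because such dienes dimerise on standing.

Step 11
Reactants: 14 (4E)-5-[(4-methoxybenzyl)oxy]-2-[(3S)-3-methyl-3-(triethylsilyloxy)cyclopent-1-en-1-yl]-4-(propan-2-yl)penta-1,4-dien-3-one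
Product: 15 triethyl{[(1E,3E)-1-[(4-methoxybenzyl)oxy]-4-[(3S)-3-methyl-3-(triethylsilyloxy)cyclopent-1-en-1-yl]-2-(propan-2-yl)penta-1,3-dien-3-yl]oxy}silane
Conditions: Et3SiH, RhCl(PPh3)3 (2 mol %), benzene, rt → 40 °C
Reagents that add atoms: triethylsilane CC[SiH](CC)CC
Why: Rhodium-catalysed 1,4-hydrosilylation of an enone with a monohydrosilane: hydrogen goes to C14 and silicon to oxygen through the s-cis oxadiene, so the siloxy group ends cis to the new methyl and C1 cis to C7, a geometry that enolisation of the saturated ketone would not give; the β-alkoxy enone half is not an acceptor.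

Step 12
Reactants: 15 triethyl{[(1E,3E)-1-[(4-methoxybenzyl)oxy]-4-[(3S)-3-methyl-3-(triethylsilyloxy)cyclopent-1-en-1-yl]-2-(propan-2-yl)penta-1,3-dien-3-yl]oxy}silane
Product: 16 triethyl{[(1R,2S)-1-[(1E)-1-[(4-methoxybenzyl)oxy]-3-methylbut-1-en-2-yl]-2-methyl-2-[(3S)-3-methyl-3-(triethylsilyloxy)cyclopent-1-en-1-yl]cyclopropyl]oxy}silane
Conditions: Et2Zn, CH2I2, N-Boc-Val-Pro-OMe of the required handedness (L,L or D,D), CH2Cl2, −20 → 0 °C
Reagents that add atoms: diiodomethane ICI
Why: Simmons–Smith cyclopropanation (Furukawa carbenoid) of the silyl enol ether, the most electron-rich alkene of the triene; the syn addition turns the alkene geometry into the cis relation of the two alkenyl arms. Because the silylated C4 centre is too remote to bias the faces, the (1R,2S) configuration is assigned to the dipeptide-bound carbenoid (asymmetric Simmons–Smith reaction of silyl enol ethers), and whichever dipeptide enantiomer delivers that configuration is taken.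

Step 13
Reactants: 16 triethyl{[(1R,2S)-1-[(1E)-1-[(4-methoxybenzyl)oxy]-3-methylbut-1-en-2-yl]-2-methyl-2-[(3S)-3-methyl-3-(triethylsilyloxy)cyclopent-1-en-1-yl]cyclopropyl]oxy}silane
Product: 17 (4S,5S,6S)-6-[(4-methoxybenzyl)oxy]-4,8-bis(triethylsilyloxy)guaia-1(10),7-diene
Conditions: toluene (base-washed glassware, trace Et3N), 70 °C
Reagents that add atoms: none
Why: A concerted [3,3]-sigmatropic shift through a boat transition state with both alkenyl arms folded over the three-membered ring: the C8–C10 bond breaks as C5–C6 forms, and the π bonds move to C1=C10 and C7=C8. The closest known reaction type is the Cope rearrangement of cis-1,2-dialkenylcyclopropanes to cyclohepta-1,4-dienes, including siloxy-substituted cases, driven by release of ring strain. Ring B is closed by ring expansion, the four carbons C1, C5, C6 and C7 being inserted into the cyclopropane bond, so no exo or endo cyclisation mode is involved. C5 and C6 are set relative to each other by the boat geometry and the alkene geometries: the two outward terminal substituents (C4 on C5 by way of ring A, the ether oxygen on C6 from the E enol ether) end cis and both hydrogens end on the α face. Both centres are set relative to C4 by the (1R,2S) cyclopropane, which decides which face of the cyclopentene C5 is presented to C6. The step needs the cis-dialkenyl isomer and a temperature below that of homolytic one-centre epimerisation; the inward positions of both termini carry only hydrogen, so the boat is accessible under mild heating. No regiochemical choice exists, so the alkene falls at C1=C10 and the carbonyl equivalent at C8.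

Step 14
Reactants: 17 (4S,5S,6S)-6-[(4-methoxybenzyl)oxy]-4,8-bis(triethylsilyloxy)guaia-1(10),7-diene
Product: 18 (4S,5S,6S,7S)-6-[(4-methoxybenzyl)oxy]-4-(triethylsilyloxy)guai-1(10)-en-8-one
Conditions: Bu4NF, AcOH, THF, −78 → −40 °C
Reagents that add atoms: none
Why: Fluoride cleaves the enol silyl ether much faster than the tertiary alkyl silyl ether, and the enolate is protonated kinetically by acetic acid; A(1,2) strain with the isopropyl group holds the C6 ether pseudo-axial on the β face, so the proton should enter C7 from the α face and leave the isopropyl group cis to the C6 oxygen. Low temperature and buffering suppress β-elimination of the C6 ether and migration of C1=C10.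

Step 15
Reactants: 18 (4S,5S,6S,7S)-6-[(4-methoxybenzyl)oxy]-4-(triethylsilyloxy)guai-1(10)-en-8-one
Product: 19 (4S,5S,6S,7S)-6-hydroxy-4-(triethylsilyloxy)guai-1(10)-en-8-one
Conditions: DDQ, CH2Cl2/pH 7 phosphate buffer, 0 °C
Reagents that add atoms: none
Why: Oxidative cleavage of a 4-methoxybenzyl ether by DDQ in buffered wet dichloromethane; the silyl ether, the ketone and the tetrasubstituted alkene should be inert at 0 °C, and the neutral medium avoids retro-aldol cleavage, dehydration and C7 epimerisation of the β-hydroxy ketone.

Step 16
Reactants: 19 (4S,5S,6S,7S)-6-hydroxy-4-(triethylsilyloxy)guai-1(10)-en-8-one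
Product: 20 (4S,5S,6R,7R,8S)-4-(triethylsilyloxy)guai-1(10)-ene-6,8-diol
Conditions: Me4NBH(OAc)3, MeCN/AcOH, −30 °C
Reagents that add atoms: none
Why: Evans–Saksena reduction: the 6-hydroxyl exchanges onto boron and delivers hydride within the molecule to the β face of the C8 carbonyl, which sets the 8α-hydroxyl (1,3-anti diol); the reagent does not reduce ketones without this ligand exchange, so the external path to the syn diol should be slow.

Step 17
Reactants: 21 4-hydroxybenzoic acid
Product: 23 4-[(tert-butyldimethylsilyl)oxy]benzoic acid, via bis-silylated silyl ester 22 (not isolated)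
Conditions: TBSCl, imidazole, DMF, rt; then AcOH/THF/H2O, rt
Reagents that add atoms: tert-butyldimethylsilyl chloride CC(C)(C)[Si](C)(C)Cl
Why: Silylation of both the phenol and the acid followed by selective hydrolysis of the much more labile silyl ester leaves the aryl silyl ether (standard protection of a hydroxy acid).

Step 18
Reactants: 20 (4S,5S,6R,7R,8S)-4-(triethylsilyloxy)guai-1(10)-ene-6,8-diol; 23 4-[(tert-butyldimethylsilyl)oxy]benzoic acid
Product: 25 (4S,5S,6R,7S,8S)-6-hydroxy-4-(triethylsilyloxy)guai-1(10)-en-8-yl 4-[(tert-butyldimethylsilyl)oxy]benzoate, via mixed anhydride 24 (not isolated)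
Conditions: 2,4,6-Cl3C6H2COCl, Et3N, THF, rt; then 20, DMAP, toluene, 0 °C → rt
Reagents that add atoms: none
Why: Yamaguchi esterification with about one equivalent of the mixed anhydride; the acyl group should go to the 8-hydroxyl, which has a methylene neighbour, and not to the 6-hydroxyl, which lies between two branched carbons and under the syn C4 silyl ether; C8 keeps its configuration.

Step 19
Reactants: 25 (4S,5S,6R,7S,8S)-6-hydroxy-4-(triethylsilyloxy)guai-1(10)-en-8-yl 4-[(tert-butyldimethylsilyl)oxy]benzoate
Product: 26 (3S,3aS,4R,5S,6S)-3,4-dihydroxy-3,8-dimethyl-5-(propan-2-yl)-1,2,3,3a,4,5,6,7-octahydroazulen-6-yl 4-hydroxybenzoate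
Conditions: Bu4NF, AcOH, THF, 0 °C → rt
Reagents that add atoms: none
Why: Fluoride buffered with acetic acid removes the aryl silyl ether and the tertiary triethylsilyl ether in one operation; buffering keeps phenoxide and alkoxide concentrations low, so the ester should neither migrate to O6 nor be cleaved, and no acid strong enough to dehydrate C4 is present.

## Compound list

1 | (S)-linalool | C=C[C@@](C)(O)CCC=C(C)C | starting material
2 | triethyl{[(3S)-3,7-dimethylocta-1,6-dien-3-yl]oxy}silane | C=C[C@@](C)(O[Si](CC)(CC)CC)CCC=C(C)C | intermediate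
3 | secondary ozonide of 2 at the trisubstituted alkene (1,2,4-trioxolane, ring CH epimers) | C=C[C@@](C)(O[Si](CC)(CC)CC)CCC1OOC(C)(C)O1 | intermediate
4 | (4S)-4-methyl-4-(triethylsilyloxy)hex-5-enal | C=C[C@@](C)(O[Si](CC)(CC)CC)CCC=O | intermediate
5 | triethyl{[(3S)-3-methylhept-1-en-6-yn-3-yl]oxy}silane | C=C[C@@](C)(O[Si](CC)(CC)CC)CCC#C | intermediate
6 | methyl isovalerate | COC(=O)CC(C)C | starting material
7 | methyl 2-formyl-3-methylbutanoate (largely enol) | COC(=O)C(C=O)C(C)C | intermediate
8 | methyl (2E)-3-[(4-methoxybenzyl)oxy]-2-(propan-2-yl)prop-2-enoate | COC(=O)/C(C(C)C)=C/OCc1ccc(OC)cc1 | intermediate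
9 | (2E)-3-[(4-methoxybenzyl)oxy]-2-(propan-2-yl)prop-2-en-1-ol | OC/C(C(C)C)=C/OCc1ccc(OC)cc1 | intermediate
10 | (2E)-3-[(4-methoxybenzyl)oxy]-2-(propan-2-yl)prop-2-enal | O=C/C(C(C)C)=C/OCc1ccc(OC)cc1 | intermediate
11 | lithium acetylide of 5 | C=C[C@@](C)(O[Si](CC)(CC)CC)CCC#C[Li] | intermediate
12 | (1E,8S)-1-[(4-methoxybenzyl)oxy]-8-methyl-2-(propan-2-yl)-8-(triethylsilyloxy)deca-1,9-dien-4-yn-3-ol (both C3 epimers) | C=C[C@@](C)(O[Si](CC)(CC)CC)CCC#CC(O)/C(C(C)C)=C/OCc1ccc(OC)cc1 | intermediate
13 | (4E)-5-[(4-methoxybenzyl)oxy]-2-[(3S)-3-methyl-3-(triethylsilyloxy)cyclopent-1-en-1-yl]-4-(propan-2-yl)penta-1,4-dien-3-ol (both C3 epimers) | C=C(C1=C[C@@](C)(O[Si](CC)(CC)CC)CC1)C(O)/C(C(C)C)=C/OCc1ccc(OC)cc1 | intermediate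
14 | (4E)-5-[(4-methoxybenzyl)oxy]-2-[(3S)-3-methyl-3-(triethylsilyloxy)cyclopent-1-en-1-yl]-4-(propan-2-yl)penta-1,4-dien-3-one | C=C(C1=C[C@@](C)(O[Si](CC)(CC)CC)CC1)C(=O)/C(C(C)C)=C/OCc1ccc(OC)cc1 | intermediate
15 | triethyl{[(1E,3E)-1-[(4-methoxybenzyl)oxy]-4-[(3S)-3-methyl-3-(triethylsilyloxy)cyclopent-1-en-1-yl]-2-(propan-2-yl)penta-1,3-dien-3-yl]oxy}silane (siloxy cis to C14, C1 cis to C7) | C/C(C1=C[C@@](C)(O[Si](CC)(CC)CC)CC1)=C(\O[Si](CC)(CC)CC)/C(C(C)C)=C/OCc1ccc(OC)cc1 | intermediate
16 | triethyl{[(1R,2S)-1-[(1E)-1-[(4-methoxybenzyl)oxy]-3-methylbut-1-en-2-yl]-2-methyl-2-[(3S)-3-methyl-3-(triethylsilyloxy)cyclopent-1-en-1-yl]cyclopropyl]oxy}silane (alkenyl arms cis) | C[C@]1(C[C@]1(O[Si](CC)(CC)CC)/C(C(C)C)=C/OCc3ccc(OC)cc3)C2=C[C@@](C)(O[Si](CC)(CC)CC)CC2 | intermediate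
17 | (4S,5S,6S)-6-[(4-methoxybenzyl)oxy]-4,8-bis(triethylsilyloxy)guaia-1(10),7-diene (4β-OSi, 5α-H, 6β-O) | CC1=C2CC[C@](C)(O[Si](CC)(CC)CC)[C@@H]2[C@H](OCc3ccc(OC)cc3)C(C(C)C)=C(O[Si](CC)(CC)CC)C1 | intermediate
18 | (4S,5S,6S,7S)-6-[(4-methoxybenzyl)oxy]-4-(triethylsilyloxy)guai-1(10)-en-8-one (7β-isopropyl) | CC1=C2CC[C@](C)(O[Si](CC)(CC)CC)[C@@H]2[C@H](OCc3ccc(OC)cc3)[C@H](C(C)C)C(=O)C1 | intermediate
19 | (4S,5S,6S,7S)-6-hydroxy-4-(triethylsilyloxy)guai-1(10)-en-8-one | CC1=C2CC[C@](C)(O[Si](CC)(CC)CC)[C@@H]2[C@H](O)[C@H](C(C)C)C(=O)C1 | intermediate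
20 | (4S,5S,6R,7R,8S)-4-(triethylsilyloxy)guai-1(10)-ene-6,8-diol (6β-OH, 8α-OH) | CC1=C2CC[C@](C)(O[Si](CC)(CC)CC)[C@@H]2[C@H](O)[C@H](C(C)C)[C@@H](O)C1 | intermediate
21 | 4-hydroxybenzoic acid | O=C(O)c1ccc(O)cc1 | starting material
22 | tert-butyldimethylsilyl 4-[(tert-butyldimethylsilyl)oxy]benzoate | CC(C)(C)[Si](C)(C)Oc1ccc(cc1)C(=O)O[Si](C)(C)C(C)(C)C | intermediate
23 | 4-[(tert-butyldimethylsilyl)oxy]benzoic acid | CC(C)(C)[Si](C)(C)Oc1ccc(cc1)C(=O)O | intermediate
24 | 4-[(tert-butyldimethylsilyl)oxy]benzoic 2,4,6-trichlorobenzoic anhydride | CC(C)(C)[Si](C)(C)Oc1ccc(cc1)C(=O)OC(=O)c1c(Cl)cc(Cl)cc1Cl | intermediate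
25 | (4S,5S,6R,7S,8S)-6-hydroxy-4-(triethylsilyloxy)guai-1(10)-en-8-yl 4-[(tert-butyldimethylsilyl)oxy]benzoate | CC1=C2CC[C@](C)(O[Si](CC)(CC)CC)[C@@H]2[C@H](O)[C@H](C(C)C)[C@@H](OC(=O)c2ccc(O[Si](C)(C)C(C)(C)C)cc2)C1 | intermediate
26 | (3S,3aS,4R,5S,6S)-3,4-dihydroxy-3,8-dimethyl-5-(propan-2-yl)-1,2,3,3a,4,5,6,7-octahydroazulen-6-yl 4-hydroxybenzoate | CC1=C2CC[C@](C)(O)[C@@H]2[C@H](O)[C@H](C(C)C)[C@@H](OC(=O)c2ccc(O)cc2)C1 | target

## Step count and least certain steps

Total: 19 steps. Longest linear sequence: 15 steps (from 6 through steps 4–16, 18 and 19); the line from 1 is 14 steps.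

**Step 13 (key step).** The most likely failure is loss of stereochemical integrity: if the crowded boat needs more heat than expected, homolytic one-centre epimerisation of the donor-substituted cyclopropane could compete and scramble C5 and C6 relative to C4. Adventitious acid could also open the siloxycyclopropane. The fallback runs the rearrangement as a charge-accelerated process at low temperature. It sets out from 14:
- Hydrosilylation with PhMe2SiH in place of Et3SiH gives the dimethyl(phenyl)silyl trienol ether F1.
- Cyclopropanation as in step 12 gives the dimethyl(phenyl)silyl cyclopropyl ether F2.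
- One equivalent of Bu4NF at −78 °C removes only this more labile silyl group and gives the tetrabutylammonium cyclopropanolate F3.
- The alkoxide on the carbon of the breaking bond should lower the barrier so that the rearrangement proceeds near 0 °C to the tetrabutylammonium enolate F4.
- Quenching with acetic acid at −78 °C returns to the route at 18.

**Step 12.** Facial selectivity may be poor, because the chiral zinc carbenoid has not been used on a tetrasubstituted siloxy triene and C4 gives no help. The 4-methoxybenzyl enol ether may also take up a second methylene. The fallback gives up reagent control and separates after the key step. From 15, the unmodified Furukawa reagent (Et2Zn, CH2I2, one equivalent) gives 16 together with the (1S,2R)-cyclopropane diastereomer F5. The mixture is heated as in step 13, and 17 is separated by chromatography from the (4S,5R,6R)-diene diastereomer F6. The route is rejoined at 17.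

**Step 11.** Geometric control may be lost if part of the hydrosilylation runs through the s-trans enone, which would put the siloxy group cis to ring A. Carbonyl 1,2-reduction, and 6π-electrocyclisation of the cis-triene if it is warmed, are further risks. The fallback uses reactivity to sort the isomers. From 14, the mixture of 15 and its C10=C8 geometric isomer F7 is cyclopropanated as in step 12. F7 gives the trans-dialkenylcyclopropane F8, which cannot reach the boat transition state and should stay unchanged at 70 °C. After step 13, 17 is separated from F8, and the route is rejoined at 17.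

**Step 14.** The enolate may expel the C6 ether (β-elimination) before it is protonated, or protonation may be unselective at C7. The fallback avoids the enolate altogether. From 17, mild aqueous acid (oxalic acid, wet THF, 0 °C) hydrolyses the enol ether by C-protonation of the neutral alkene and loss of silanol from the oxocarbenium ion. It returns to 18, and no new compound is made (F0).

**Step 16.** Internal hydride delivery has to take place on the face that also carries the isopropyl group. If external attack from the open α face wins, the 8β-alcohol results. The selective acylation of step 18 is the second point that could fail here. The fallback inverts C8 during esterification and keeps O6 protected. It sets out from 18: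
- LiBH(s-Bu)3 at −78 °C attacks anti to the isopropyl group and gives the 8β-alcohol F9, with the 6-ether still in place.
- Mitsunobu esterification with 23 (PPh3, diisopropyl azodicarboxylate) inverts C8 and gives the 6-O-(4-methoxybenzyl) ester F10.
- DDQ in buffered dichloromethane removes the benzyl ether and returns to the route at 25.

## Further compounds

F1 | step 13 | dimethyl(phenyl)silyl analogue of 15 (siloxy cis to C14) | C/C(C1=C[C@@](C)(O[Si](CC)(CC)CC)CC1)=C(\O[Si](C)(C)c1ccccc1)/C(C(C)C)=C/OCc1ccc(OC)cc1
F2 | step 13 | dimethyl(phenyl)silyl analogue of 16, (1R,2S) | C[C@]1(C[C@]1(O[Si](C)(C)c4ccccc4)/C(C(C)C)=C/OCc3ccc(OC)cc3)C2=C[C@@](C)(O[Si](CC)(CC)CC)CC2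
F3 | step 13 | tetrabutylammonium (1R,2S)-cyclopropanolate corresponding to 16 | C[C@]1(C[C@]1([O-])/C(C(C)C)=C/OCc3ccc(OC)cc3)C2=C[C@@](C)(O[Si](CC)(CC)CC)CC2.CCCC[N+](CCCC)(CCCC)CCCC
F4 | step 13 | tetrabutylammonium C7=C8 enolate corresponding to 18 | CC1=C2CC[C@](C)(O[Si](CC)(CC)CC)[C@@H]2[C@H](OCc3ccc(OC)cc3)C(C(C)C)=C([O-])C1.CCCC[N+](CCCC)(CCCC)CCCC
F5 | step 12 | (1S,2R)-cyclopropane diastereomer of 16 | C[C@@]1(C[C@@]1(O[Si](CC)(CC)CC)/C(C(C)C)=C/OCc3ccc(OC)cc3)C2=C[C@@](C)(O[Si](CC)(CC)CC)CC2
F6 | step 12 | (4S,5R,6R)-diastereomer of 17 | CC1=C2CC[C@](C)(O[Si](CC)(CC)CC)[C@H]2[C@@H](OCc3ccc(OC)cc3)C(C(C)C)=C(O[Si](CC)(CC)CC)C1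
F7 | step 11 | C10=C8 geometric isomer of 15 (siloxy cis to ring A) | C/C(C1=C[C@@](C)(O[Si](CC)(CC)CC)CC1)=C(/O[Si](CC)(CC)CC)\C(C(C)C)=C\OCc1ccc(OC)cc1
F8 | step 11 | trans-dialkenylcyclopropane from F7, (1S,2S) isomer shown | C[C@]1(C[C@@]1(O[Si](CC)(CC)CC)/C(C(C)C)=C/OCc3ccc(OC)cc3)C2=C[C@@](C)(O[Si](CC)(CC)CC)CC2
F0 | step 14 | none | none
F9 | step 16 | 8β-alcohol: 6-[(4-methoxybenzyl)oxy]-4-(triethylsilyloxy)guai-1(10)-en-8β-ol | CC1=C2CC[C@](C)(O[Si](CC)(CC)CC)[C@@H]2[C@H](OCc3ccc(OC)cc3)[C@H](C(C)C)[C@H](O)C1
F10 | step 16 | 6-O-(4-methoxybenzyl) ether of 25 | CC1=C2CC[C@](C)(O[Si](CC)(CC)CC)[C@@H]2[C@H](OCc3ccc(OC)cc3)[C@H](C(C)C)[C@@H](OC(=O)c2ccc(O[Si](C)(C)C(C)(C)C)cc2)C1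
A1 | alternative 1 | 1-diazo-4-[4-methoxy-2-methyl-5-(propan-2-yl)phenyl]butan-2-one | [N-]=[N+]=CC(=O)CCc1cc(C(C)C)c(OC)cc1C
A2 | alternative 1 | bicyclic cycloheptatriene (azulenone) with C4 ketone, C8 methyl enol ether and C5 stereocentre | CC1=C2CCC(=O)[C@@H]2C=C(C(C)C)C(OC)=C1
A3 | alternative 2 | iodoalkyne: C2 iodide, C4 triethylsilyl ether, C5 with silyloxymethyl and C1≡C10 alkyne carrying the C9–C8 diethyl acetal | ICC[C@](C)(O[Si](CC)(CC)CC)[C@H](CO[Si](C)(C)C(C)(C)C)C#CCC(OCC)OCC
A4 | alternative 2 | alkylidenecyclopentane with C9 cis to C5 | C/C(CC(OCC)OCC)=C1\CC[C@](C)(O[Si](CC)(CC)CC)[C@@H]1CO[Si](C)(C)C(C)(C)C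
A5 | alternative 3 | cis-4,5-epoxygermacr-1(10)E-ene bis-silyl ether ester | C/C1=C\CC[C@]2(C)O[C@@H]2[C@H](O[Si](C)(C)C(C)(C)C)[C@H](C(C)C)[C@@H](OC(=O)c3ccc(O[Si](C)(C)C(C)(C)C)cc3)C1
A6 | alternative 3 | bis-silyl ether of the target | CC1=C2CC[C@](C)(O)[C@@H]2[C@H](O[Si](C)(C)C(C)(C)C)[C@H](C(C)C)[C@@H](OC(=O)c2ccc(O[Si](C)(C)C(C)(C)C)cc2)C1
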